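The runs come from a simulation on assumed constants, and the scatter is random.

The midnight run is this same flask followed to 50.0 min: after a short lag, target climbs from 10% at 12.0 min to 53% at 50.0 min, nearly straight.

all flasks: starting material 0.057 M; gas phase 32 mM (held); free catalyst 0.2 mol%
- midnight: the very flask that is asked about, followed so far
- flask: time 1.5 h

- midnight (time / min: target / %): 2.50: 1; 6.00: 2; 12.0: 10; 20.0: 21; 25.0: 27; 40.0: 42; 50.0: 53

(scatter of a reading: 1.5 percentage points)

- at the start none of the gas is dissolved
- candidate steps: gas phase <-> dissolved gas; starting material + dissolved gas + free catalyst -> free catalyst + target; 2 free catalyst -> spent catalyst; dissolved gas + target -> over-reaction product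

- amount of target at 1.5 h, in percent of the starting material charged
- the change that raises the amount of target at 1.5 h, in percent of the starting material charged most ("none" if none brings more than 2 percentage points) (beta / zeta / epsilon / none)
- amount of target at 1.5 h, in percent of the starting material charged, after zeta

- beta: doubling the transfer coefficient of the gas phase, all else as stated
- zeta: doubling the saturation concentration of gas phase, all else as stated
- epsilon: doubling the amount of free catalyst, all else as stated

The bench rule is to extend the line. Its slope is 0.0113 min⁻¹ of the charge, which puts target at 98.2% at 1.5 h. But if what reacted is read as target, starting material fell by a factor of 1.91 along that line, so if the rate follows it, something else rose to compensate. I suspect dissolved gas, which starts at none and has a ceiling of 32 mM.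

Slope times 0.057 M, divided by that ceiling, gives as a reading 0.0202 min⁻¹, the needed transfer coefficient: the smallest coefficient that could feed the line, at one gas per starting material. If transfer were the rate-limiting step, the solution would stay near empty and I would expect no lag. I therefore take the true coefficient k to be larger, which holds c(dissolved gas) near the fraction 1 − needed/k of saturation. Once that level stops rising, the rate should follow starting material, so I reckon 82.1%, and less if catalyst dies. At equal demand, my rule gives 2 times as much dissolved gas under zeta as under beta, so of these two I choose zeta; I have no reckoning for epsilon from these readings, and zeta is my pick.

The forecast, reading “gas transfer limiting the rate”, gives 85% (76% to 93%), higher than mine. It names beta as the best change and gives 90% (72% to 98%) after zeta.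

The flask gives 72.5%. Zeta adds 17 percentage points, more than beta's 9.1 points or epsilon's 7.2 points, and reaches 89.1%.

    gas phase ⇌ dissolved gas, rate k1*(csat - [dissolved gas]) (kL = 0.0550 min⁻¹)
    starting material + dissolved gas + free catalyst → free catalyst + target (k = 16000 M⁻² min⁻¹)
    2 free catalyst → spent catalyst (k = 110 M⁻¹ min⁻¹)
    dissolved gas + target → over-reaction product (k = 0.0230 M⁻¹ min⁻¹)

The true coefficient, 0.055 min⁻¹, is 2.72 times the needed one, so the rule puts dissolved gas in this flask at 63.3% of saturation, and at 0.750 h it stands at 60.3%. In the neighbour with 0.05 mol% of free catalyst, the mean demand over the run gives 82.7% of saturation by the same rule, and at 1.50 h that flask holds 0.0266 M of dissolved gas, 83.1% of saturation.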